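**Assumptions:** I use natural-product numbering (furan C1–C4, chain C5–C19). The SMILES reads as 7E, 11E, 10S, 15R, 16S. (−)-Sparteine, the D-fructose-derived Shi ketone and isopropenyl-Bpin are treated as commercial.

## Retrosynthetic overview
1. The last bond formed is C9–C10. Target 15 comes from enal 14 and the α-chiral β-methallylboronate (R)-6. One stereospecific, protecting-group-free allylboration makes the C–C bond, the 10S carbinol and the 7E olefin together, replacing the usual C10–C11 vinylmetal/aldehyde coupling with redox correction.
2. (R)-6 comes from sparteine lithiation–borylation of carbamate 4 with isopropenyl-Bpin. Carbamate 4 comes from 3-bromofuran and oxetane, so the furan ring is bought, not built.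
3. Enal 14 comes from the (15R,16R)-epoxy ester 11 by invertive 5-exo lactonization. This anti-addition to an E-olefin gives the required erythro 15R,16S pair. Syn-dihydroxylation of the same olefin would give the wrong diastereomer.
4. Epoxide 11 comes from Shi epoxidation of dienoate 10, which comes from Johnson–Claisen rearrangement of 8, which comes from a Schenck ene reaction on geranyl acetate.
5. The γ-lactone (step 7) is the only ring formed. All oxidations (¹O2, Oxone, MnO2) are finished before the oxidation-sensitive furan enters in step 10.

## Route

**Step 1**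
Reactants: 1, 3-bromofuran; 2, oxetane
Product: 3, 3-(furan-3-yl)propan-1-ol
Conditions: n-BuLi, THF, −78 °C; then 2, BF3·OEt2, −78 °C
Reagents that add atoms: none beyond reactant 2 (oxetane, C1COC1)
Why: Br/Li exchange gives 3-furyllithium, which is positionally stable at −78 °C and opens the BF3-activated oxetane (Lewis-acid-assisted SN2 ring opening), installing C5–C7 in one step with no stereocentre.

**Step 2**
Reactants: 3
Product: 4, 3-(furan-3-yl)propyl N,N-diisopropylcarbamate
Conditions: i-Pr2NCOCl, Et3N, CH2Cl2, reflux
Reagents that add atoms: N,N-diisopropylcarbamoyl chloride, CC(C)N(C(C)C)C(=O)Cl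
Why: Simple O-carbamoylation installs the Hoppe directing and leaving group.

**Step 3**
Reactants: 4; 5, isopropenylboronic acid pinacol ester
Product: 6, 2-[(3R)-5-(furan-3-yl)-2-methylpent-1-en-3-yl]-4,4,5,5-tetramethyl-1,3,2-dioxaborolane
Conditions: s-BuLi (1.15 equiv), (−)-sparteine, Et2O, −78 °C, 5 h; 5, −78 °C, 1 h; MgBr2·OEt2, then reflux
Reagents that add atoms: none beyond reactant 5 (the OCb group is expelled)
Why: In this Hoppe asymmetric deprotonation and lithiation–borylation, the carbamate-directed s-BuLi/(−)-sparteine complex removes the pro-S H faster than it lithiates the furan, the (S)-organolithium is borylated with retention, and the alkenyl 1,2-metallate shift displaces OCb with inversion to set C7 as R (about 96:4 er).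

**Step 4**
Reactants: 7, geranyl acetate
Product: 8, (2E)-6-hydroxy-3,7-dimethylocta-2,7-dien-1-yl acetate (racemic)
Conditions: O2, TPP (cat.), visible light, CH2Cl2, 0 °C; then PPh3
Reagents that add atoms: dioxygen, O=O (one O retained)
Why: The Schenck ene reaction of ¹O2 attacks only the electron-rich 6,7-olefin because the 2,3-olefin is deactivated by the allylic acetate, giving after reduction 8 plus a separable tertiary regioisomer (about 1:1), and the racemic carbinol is erased in step 5.

**Step 5**
Reactants: 8; 9, triethyl orthoacetate
Product: 10, ethyl (4E,8E)-10-acetoxy-4,8-dimethyldeca-4,8-dienoate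
Conditions: 9 (excess), EtCO2H (cat.), 138 °C, distil off EtOH
Reagents that add atoms: none beyond reactant 9
Why: In the Johnson–Claisen [3,3] rearrangement, a chair transition state with the chain equatorial (avoiding the 1,3-diaxial clash with OEt) gives the 4E trisubstituted olefin (≥95:5) and adds C18–C19.

**Step 6**
Reactants: 10
Product: 11, ethyl 3-[(2R,3R)-3-[(3E)-5-acetoxy-3-methylpent-3-en-1-yl]-2-methyloxiran-2-yl]propanoate
Conditions: D-fructose-derived Shi ketone (30 mol %), Oxone, K2CO3, Bu4NHSO4, MeCN–DMM/aq. Na2B4O7–EDTA (pH 10.5), 0 °C
Reagents that add atoms: Oxone (KHSO5), [K+].[O-]S(=O)(=O)OO (one O)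
Why: Shi asymmetric epoxidation through the spiro dioxirane transition state gives the (R,R)-epoxide of the isolated E-trisubstituted olefin (about 90–94% ee) and leaves the acetate-deactivated olefin untouched, setting C15 as R and C16 provisionally as R.

**Step 7**
Reactants: 11
Product: 12, (5S)-5-[(1R,4E)-1,6-dihydroxy-4-methylhex-4-en-1-yl]-5-methyloxolan-2-one
Conditions: LiOH, THF–MeOH–H2O, 0 °C→rt; then aq. citric acid to pH 3–4, rt (cat. PPTS if needed)
Reagents that add atoms: lithium hydroxide/water, [Li+].[OH-] (one O ends up in the carboxyl)
Why: Saponification frees the acid and C10–OH, and on acidification a 5-exo-tet epoxide-opening lactonization occurs at tertiary C16 with inversion (16R→16S) while the C15–O bond stays intact (15R).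

**Step 8**
Reactants: 12
Product: 13, (2E,6R)-6-hydroxy-3-methyl-6-[(2S)-2-methyl-5-oxooxolan-2-yl]hex-2-enal
Conditions: activated MnO2, CH2Cl2, rt
Reagents that add atoms: none
Why: Chemoselective allylic oxidation converts only the primary allylic alcohol, leaves the hindered non-allylic C15–OH untouched and retains the E geometry.

**Step 9**
Reactants: 13
Product: 14, (1R,4E)-4-methyl-1-[(2S)-2-methyl-5-oxooxolan-2-yl]-6-oxohex-4-en-1-yl acetate
Conditions: Ac2O, pyridine, DMAP (5 mol %), CH2Cl2, 0 °C→rt
Reagents that add atoms: acetic anhydride, CC(=O)OC(C)=O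
Why: DMAP-catalysed acylation of the only hydroxyl installs the C15 acetate before C10–OH exists, and the mild, short conditions avoid enal E/Z isomerization or dienyl acetate formation.

**Step 10 (key step)**
Reactants: 14; 6 (1.3 equiv)
Product: 15, 15-acetylirciformonin B, (1R,4E,6S,8E)-11-(furan-3-yl)-6-hydroxy-4,8-dimethyl-1-[(2S)-2-methyl-5-oxooxolan-2-yl]undeca-4,8-dien-1-yl acetate
Conditions: 6, n-BuLi (1.3 equiv), THF, −78 °C, 15 min; TFAA (1.4 equiv), −78 °C, 30 min; then 14, −78 °C→rt; pH 7 buffer/H2O2, 0 °C
Reagents that add atoms: none (n-Bu and CF3CO leave with the boron by-product; the carbinol H comes from work-up)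
Why: This is a stereospecific type-I allylboration through an in situ allyl(butyl)borinic ester, whose B-butyl group forces the C7 substituent pseudo-equatorial in the closed chair, so the 7E olefin forms, C7-(R) chirality is relayed suprafacially to the Si face of the enal to give 10S, the ester groups are inert, and minor enantiomers of either fragment end up as separable diastereomers.

## Compound list
| No. | Name | SMILES | Role |
|---|---|---|---|
| 1 | 3-bromofuran | Brc1ccoc1 | starting material |
| 2 | oxetane | C1COC1 | starting material |
| 3 | 3-(furan-3-yl)propan-1-ol | OCCCc1ccoc1 | intermediate |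
| 4 | 3-(furan-3-yl)propyl N,N-diisopropylcarbamate | CC(C)N(C(C)C)C(=O)OCCCc1ccoc1 | intermediate |
| 5 | isopropenylboronic acid pinacol ester | C=C(C)B1OC(C)(C)C(C)(C)O1 | starting material |
| 6 | (R)-α-[2-(3-furyl)ethyl]-β-methallyl pinacol boronate | C=C(C)[C@@H](CCc1ccoc1)B1OC(C)(C)C(C)(C)O1 | intermediate |
| 7 | geranyl acetate | CC(C)=CCC/C(C)=C/COC(C)=O | starting material |
| 8 | (2E)-6-hydroxy-3,7-dimethylocta-2,7-dien-1-yl acetate (rac) | C=C(C)C(O)CC/C(C)=C/COC(C)=O | intermediate |
| 9 | triethyl orthoacetate | CC(OCC)(OCC)OCC | starting material |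
| 10 | ethyl (4E,8E)-10-acetoxy-4,8-dimethyldeca-4,8-dienoate | CCOC(=O)CC/C(C)=C/CC/C(C)=C/COC(C)=O | intermediate |
| 11 | (15R,16R)-epoxy ester | CCOC(=O)CC[C@@]1(C)O[C@@H]1CC/C(C)=C/COC(C)=O | intermediate |
| 12 | (15R,16S)-diol lactone | O[C@H](CC/C(C)=C/CO)[C@]1(C)CCC(=O)O1 | intermediate |
| 13 | hydroxy enal lactone | O[C@H](CC/C(C)=C/C=O)[C@]1(C)CCC(=O)O1 | intermediate |
| 14 | acetoxy enal lactone | CC(=O)O[C@H](CC/C(C)=C/C=O)[C@]1(C)CCC(=O)O1 | intermediate |
| 15 | 15-acetylirciformonin B | CC(=O)O[C@H](CC/C(C)=C/[C@@H](O)C/C(C)=C/CCc1ccoc1)[C@]1(C)CCC(=O)O1 | target |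

## Summary
**Total steps:** 10. **Longest linear sequence:** 7 (steps 4–10). The side arm is 3 steps (1–3).

**Three steps most likely to fail, each with a fallback**
1. **Step 10.** The hindered β,β-disubstituted enal may erode E/Z selectivity or chirality transfer, or allow a borotropic shift.
   - Fallback: separate bond formation from stereoinduction. Pre-build the 7E olefin as (E)-3-(5-chloro-4-methylpent-3-enyl)furan and add it to 14 as the α-selective, geometry-retentive allylbarium reagent. Then oxidise C10 to the dienone (DMP) and set 10S by CBS reduction.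
2. **Step 3.** Furan C2/C5 lithiation may compete with the carbamate deprotonation.
   - Fallback: move the chirality source onto boron. Run a Matteson homologation of the DICHED 2-(furan-3-yl)ethylboronate (from 3-vinylfuran hydroboration) with LiCHCl2/ZnCl2. Follow with isopropenylMgBr displacement and diol exchange to pinacol, so no alkyllithium ever meets the furan.
3. **Steps 6/7.** The ee or site selectivity of the epoxidation may fall short, or the opening at tertiary C16 may leak toward SN1.
   - Fallback: use the carbinol of 8 instead of destroying it. Sharpless kinetic resolution/epoxidation of rac-8 gives the erythro (15R,16S) epoxy alcohol. Open the terminal epoxide at C17 with malonate (in situ lactonization) and decarboxylate (Krapcho). The C16–O bond is then never broken.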